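Flavanone numbering is used throughout; ring A is the phloroglucinol ring and ring C the pyranone.

**Plan**

- **Retrosynthesis:** four benzyl-type groups are removed first. The cuts then follow in this order: C2–C3 in ring C, C3–C4 (a diazomethyl carbon on an aroyl chloride), C4–C4a (a formyl group), and last the bond between the bridging CH2 and the catechol ring.
- **Enabling feature:** seen from ring A, the O1–C2(H)–Ph part of ring C is only an O-benzyl group on C8a. The carbon that becomes C3 hangs on the neighbouring C4a through the C4 carbonyl, so it faces that OCH2 group across the six-atom array C3–C4–C4a–C8a–O1–C2. A carbene at C3 can therefore insert into a C–H bond that O1 and phenyl both activate.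
- **Forward order:** the two purchased arenes are joined first by aryllithium addition to the ring A aldehyde and ionic reduction, which turns the old formyl carbon into the bridging CH2. C4 and C3 are then added one carbon at a time. Ring C is the only ring built, and it closes in step 9.
- **Regiochemistry:** the benzyl group placed para to the original aldehyde ends up on O1. Magnesium-directed formylation can only enter between that ether and the free O5 phenol, which puts the benzyl substituent at C6 and not at C8.
- **Stereochemistry:** the single stereocentre C2 (S) comes from a chiral dirhodium carboxylate that selects one of the two enantiotopic benzylic hydrogens. Only a neutral hydrogenolysis follows.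

Key step: step 9

Assumption: the sense of induction of the prolinate catalyst on this substrate cannot be predicted with certainty. The route is written for the Rh2(DOSP)4 enantiomer giving 2S, which is assigned by a first run.

**Step 1**
Reactants: 1 2,4,6-trihydroxybenzaldehyde; 2 benzyl bromide (2 equiv)
Product: 3 2,4-bis(benzyloxy)-6-hydroxybenzaldehyde
Conditions: K2CO3 (2 equiv), DMF, 0 °C to rt
Reagents that add atoms: none
Why: Williamson etherification alkylates the unchelated 4-OH and one of the two equivalent ortho OH groups, while the last OH is held in a hydrogen bond to the formyl oxygen and stays free; the para benzyl group is the one that later supplies C2 and the phenyl ring.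

**Step 2**
Reactants: 4 3-bromobenzene-1,2-diol (3-bromocatechol); 2 benzyl bromide (2 equiv)
Product: 5 1,2-bis(benzyloxy)-3-bromobenzene
Conditions: K2CO3, DMF, 60 °C
Reagents that add atoms: none
Why: Williamson etherification masks both catechol oxygens as groups that tolerate halogen–lithium exchange at low temperature and fall in the final hydrogenolysis.

**Step 3**
Reactants: 5 1,2-bis(benzyloxy)-3-bromobenzene; 3 2,4-bis(benzyloxy)-6-hydroxybenzaldehyde
Product: 8 3,5-bis(benzyloxy)-2-{[2,3-bis(benzyloxy)phenyl](hydroxy)methyl}phenol (racemic), via aryllithium 6 (not isolated), via sodium phenoxide 7 (not isolated)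
Conditions: 5, n-BuLi, THF, −78 °C; separately 3, NaH, THF, 0 °C; combine at −78 °C, then to 0 °C; aq NH4Cl; used crude
Reagents that add atoms: n-butyllithium, [Li]CCCC (Li of 6 only); sodium hydride, [Na+].[H-] (Na of 7 only)
Why: Bromine–lithium exchange is followed by 1,2-addition of the aryllithium to the aldehyde, prior deprotonation of the phenol saves a second equivalent of 6, and the new carbinol centre is racemic but is removed in step 4.

**Step 4**
Reactants: 8 the diaryl carbinol
Product: 9 3,5-bis(benzyloxy)-2-[2,3-bis(benzyloxy)benzyl]phenol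
Conditions: Et3SiH, TFA, CH2Cl2, −40 to 0 °C
Reagents that add atoms: none
Why: In this ionic hydrogenation the acid ionises the doubly benzylic alcohol to a cation stabilised by the three oxygen donors of ring A, and the silane should deliver hydride well before the benzyl ethers are attacked at this temperature.

**Step 5**
Reactants: 9 3,5-bis(benzyloxy)-2-[2,3-bis(benzyloxy)benzyl]phenol; 10 paraformaldehyde
Product: 11 4,6-bis(benzyloxy)-3-[2,3-bis(benzyloxy)benzyl]-2-hydroxybenzaldehyde
Conditions: MgCl2, Et3N, THF, reflux; then 1 M HCl
Reagents that add atoms: none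
Why: In the Casnati–Skattebøl ortho-formylation the magnesium phenoxide delivers formaldehyde only to a carbon ortho to its oxygen and a second formaldehyde oxidises the resulting benzylic alkoxide, and because the other ortho carbon already carries the benzyl substituent the formyl group can only enter at C4a.

**Step 6**
Reactants: 11 the salicylaldehyde
Product: 12 benzyl 3,5-bis(benzyloxy)-2-[2,3-bis(benzyloxy)benzyl]-6-formylphenyl carbonate
Conditions: CbzCl, i-Pr2NEt, DMAP (cat.), CH2Cl2, 0 °C to rt
Reagents that add atoms: benzyl chloroformate, O=C(Cl)OCc1ccccc1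
Why: DMAP-catalysed O-acylation turns the chelated O5 phenol into a benzyl carbonate, which has no nucleophilic oxygen and no C–H bond within reach of C3 and leaves by hydrogenolysis together with the benzyl ethers.

**Step 7**
Reactants: 12 the carbonate aldehyde
Product: 13 4,6-bis(benzyloxy)-3-[2,3-bis(benzyloxy)benzyl]-2-{[(benzyloxy)carbonyl]oxy}benzoic acid
Conditions: NaClO2, NaH2PO4, 2-methyl-2-butene (excess), t-BuOH/THF/H2O, 0 °C to rt
Reagents that add atoms: sodium chlorite, [Na+].[O-]Cl=O
Why: Pinnick oxidation at buffered pH converts the hindered aldehyde into the acid without touching carbonate or ethers, and the excess alkene traps HOCl before it can chlorinate C8.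

**Step 8**
Reactants: 13 the benzoic acid; 14 (trimethylsilyl)diazomethane
Product: 17 benzyl 3,5-bis(benzyloxy)-2-[2,3-bis(benzyloxy)benzyl]-6-(diazoacetyl)phenyl carbonate, via acid chloride 15 (not isolated), via silyl diazoketone 16 (not isolated)
Conditions: Me2C=C(Cl)NMe2, CH2Cl2, 0 °C to rt; then 14, Et3N, THF/MeCN, 0 °C; aq NaHCO3
Reagents that add atoms: 1-chloro-N,N,2-trimethylprop-1-en-1-amine, CC(C)=C(Cl)N(C)C (Cl of 15 only)
Why: This is an Arndt–Eistert-type acylation of a diazoalkane in which the neutral chloroenamine makes the aroyl chloride without HCl, C-acylation of 14 with Et3N as scavenger gives the silyl diazoketone, and its C–Si bond is hydrolysed on work-up; acid is excluded throughout because a protonated diazoketone would be captured by the neighbouring benzyl ether oxygen.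

**Step 9**
Reactants: 17 the diazoketone
Product: 18 (2S)-7-(benzyloxy)-6-[2,3-bis(benzyloxy)benzyl]-4-oxo-2-phenyl-3,4-dihydro-2H-chromen-5-yl benzyl carbonate
Conditions: Rh2(DOSP)4 [dirhodium tetrakis(N-(4-dodecylbenzenesulfonyl)prolinate)] (1 mol %, the enantiomer that gives 2S), CH2Cl2, 4 Å MS, rt, slow addition of 17 at high dilution
Reagents that add atoms: none
Why: The dirhodium carboxylate binds the diazo carbon of 17, N2 leaves, and the electrophilic rhodium carbene at C3 inserts into a benzylic C–H bond of the ortho OCH2Ph group through a concerted three-centre transition state, in which the migrating hydrogen takes on hydride character while C2–C3 forms and the catalyst is released. The closest known reaction type is the dirhodium-catalysed enantioselective intramolecular C–H insertion of 2-alkoxyaryl diazoketones, which gives 2-substituted chroman-4-ones. Ring C closes by 1,6-insertion through the array C3–C4–C4a–C8a–O1–C2, and the usually preferred 1,5-mode is not available because the fifth atom is O1 on one side and O5 on the other. C2 is set by the catalyst alone, whose four arylsulfonylprolinate ligands make the two enantiotopic hydrogens of the OCH2Ph group unequal in the transition state, so that replacement of one of them by C3 gives the 2S centre. Site selectivity rests on the substrate: the reacting C–H is activated by both O1 and phenyl, the benzyl ethers on O7 and on the catechol ring cannot reach C3, and the O5 carbonate has its nearest C–H eight atoms away. Insertion must also win over attack of O1 on the carbene (a five-membered oxonium ylide followed by benzyl shift), which is helped by the low basicity of an aryl ether oxygen tied into the acyl-substituted ring, by the non-nucleophilic carbonate on O5, and by slow addition at high dilution, which also suppresses carbene dimerisation.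

**Step 10**
Reactants: 18 the protected flavanone
Product: 19 (2S)-6-(2,3-dihydroxybenzyl)-5,7-dihydroxy-2-phenyl-2,3-dihydro-4H-chromen-4-one (CNP0348560.1)
Conditions: H2 (1 atm), 10% Pd/C, EtOAc/MeOH, rt
Reagents that add atoms: none
Why: Catalytic hydrogenolysis cleaves the three aryl benzyl ethers and the benzyl carbonate (which then loses CO2) under neutral conditions, so the base-sensitive C2 centre is not scrambled by ring opening to the chalcone, and the cyclic C2–O1 bond and the strongly donor-substituted C4 ketone of flavanones are known to tolerate such conditions.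

**Compound list**

1 | 2,4,6-trihydroxybenzaldehyde | O=Cc1c(O)cc(O)cc1O | starting material
2 | benzyl bromide | BrCc1ccccc1 | starting material
3 | 2,4-bis(benzyloxy)-6-hydroxybenzaldehyde | O=Cc1c(O)cc(OCc2ccccc2)cc1OCc3ccccc3 | intermediate
4 | 3-bromobenzene-1,2-diol | Oc1cccc(Br)c1O | starting material
5 | 1,2-bis(benzyloxy)-3-bromobenzene | Brc1cccc(OCc2ccccc2)c1OCc3ccccc3 | intermediate
6 | [2,3-bis(benzyloxy)phenyl]lithium | [Li]c1cccc(OCc2ccccc2)c1OCc3ccccc3 | intermediate
7 | sodium 3,5-bis(benzyloxy)-2-formylphenolate | [Na+].[O-]c1cc(OCc2ccccc2)cc(OCc3ccccc3)c1C=O | intermediate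
8 | 3,5-bis(benzyloxy)-2-{[2,3-bis(benzyloxy)phenyl](hydroxy)methyl}phenol, racemic | OC(c1c(O)cc(OCc2ccccc2)cc1OCc3ccccc3)c4cccc(OCc5ccccc5)c4OCc6ccccc6 | intermediate
9 | 3,5-bis(benzyloxy)-2-[2,3-bis(benzyloxy)benzyl]phenol | Oc1cc(OCc2ccccc2)cc(OCc3ccccc3)c1Cc4cccc(OCc5ccccc5)c4OCc6ccccc6 | intermediate
10 | paraformaldehyde (written as the monomer formaldehyde) | C=O | starting material
11 | 4,6-bis(benzyloxy)-3-[2,3-bis(benzyloxy)benzyl]-2-hydroxybenzaldehyde | O=Cc1c(O)c(Cc2cccc(OCc3ccccc3)c2OCc4ccccc4)c(OCc5ccccc5)cc1OCc6ccccc6 | intermediate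
12 | benzyl 3,5-bis(benzyloxy)-2-[2,3-bis(benzyloxy)benzyl]-6-formylphenyl carbonate | O=Cc1c(OC(=O)OCc2ccccc2)c(Cc3cccc(OCc4ccccc4)c3OCc5ccccc5)c(OCc6ccccc6)cc1OCc7ccccc7 | intermediate
13 | 4,6-bis(benzyloxy)-3-[2,3-bis(benzyloxy)benzyl]-2-{[(benzyloxy)carbonyl]oxy}benzoic acid | OC(=O)c1c(OC(=O)OCc2ccccc2)c(Cc3cccc(OCc4ccccc4)c3OCc5ccccc5)c(OCc6ccccc6)cc1OCc7ccccc7 | intermediate
14 | (trimethylsilyl)diazomethane | C[Si](C)(C)C=[N+]=[N-] | starting material
15 | 4,6-bis(benzyloxy)-3-[2,3-bis(benzyloxy)benzyl]-2-{[(benzyloxy)carbonyl]oxy}benzoyl chloride | ClC(=O)c1c(OC(=O)OCc2ccccc2)c(Cc3cccc(OCc4ccccc4)c3OCc5ccccc5)c(OCc6ccccc6)cc1OCc7ccccc7 | intermediate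
16 | benzyl 3,5-bis(benzyloxy)-2-[2,3-bis(benzyloxy)benzyl]-6-[diazo(trimethylsilyl)acetyl]phenyl carbonate | C[Si](C)(C)C(=[N+]=[N-])C(=O)c1c(OC(=O)OCc2ccccc2)c(Cc3cccc(OCc4ccccc4)c3OCc5ccccc5)c(OCc6ccccc6)cc1OCc7ccccc7 | intermediate
17 | benzyl 3,5-bis(benzyloxy)-2-[2,3-bis(benzyloxy)benzyl]-6-(diazoacetyl)phenyl carbonate | [N-]=[N+]=CC(=O)c1c(OC(=O)OCc2ccccc2)c(Cc3cccc(OCc4ccccc4)c3OCc5ccccc5)c(OCc6ccccc6)cc1OCc7ccccc7 | intermediate
18 | (2S)-7-(benzyloxy)-6-[2,3-bis(benzyloxy)benzyl]-4-oxo-2-phenyl-3,4-dihydro-2H-chromen-5-yl benzyl carbonate | O=C1C[C@@H](c2ccccc2)Oc3cc(OCc4ccccc4)c(Cc5cccc(OCc6ccccc6)c5OCc7ccccc7)c(OC(=O)OCc8ccccc8)c31 | intermediate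
19 | (2S)-6-(2,3-dihydroxybenzyl)-5,7-dihydroxy-2-phenyl-2,3-dihydro-4H-chromen-4-one | O=C1C[C@@H](c2ccccc2)Oc2cc(O)c(Cc3cccc(O)c3O)c(O)c21 | target

Total step count: 10. Longest linear sequence: 9 steps (1, 3, 4, 5, 6, 7, 8, 9, 10; the branch through step 2 is equally long).

**Steps most likely to fail**

(1) The carbene insertion, step 9. Attack of O1 on the carbene with subsequent benzyl migration may outrun insertion, or the catalyst may discriminate weakly between the two enantiotopic hydrogens.

- The fallback leaves carbene chemistry and sets C2 by asymmetric conjugate arylation of a chromone. It sets out from acid chloride 15, made from 13 as in step 8.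
- Stille acylation with tributyl[(Z)-2-ethoxyethenyl]stannane and PdCl2(PPh3)2 in toluene should give the (E)-β-ethoxyvinyl ketone F1.
- MgBr2·OEt2 in toluene/Et2O removes only the benzyl ether that can chelate with the ketone and gives the ortho-hydroxyaryl enone F2. On acidic work-up this adds to the enone and loses ethanol to give the chromone F3.
- Phenylboronic acid is then added to C2 with Pd(OCOCF3)2, the t-BuPyOx enantiomer that delivers 2S, NH4PF6 and water in ClCH2CH2Cl at 60 °C. This comes back to the route at 18.

(2) The diazoketone formation, step 8. C-acylation of the bulky silyl diazomethane by the doubly ortho-substituted aroyl chloride may be sluggish, or nitrogen may be lost under traces of acid with participation of the neighbouring benzyl ether.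

- The fallback brings in C3 as a small, strongly nucleophilic sulfur ylide and installs the nitrogen afterwards. It sets out from acid chloride 15.
- Dimethylsulfoxonium methylide (from Me3S(O)I and KOt-Bu, 2 equiv, THF, 0 °C) should give the keto sulfoxonium ylide F4.
- LiBr and methanesulfonic acid in THF displace dimethyl sulfoxide and give the α-bromo ketone F5.
- N,N'-ditosylhydrazine with DBU in THF at 0 °C converts the bromoacetyl group into the diazoacetyl group. This comes back to the route at 17.

(3) The aryllithium addition, step 3. The phenoxide strongly deactivates the aldehyde and may resist addition, and the very easily ionised carbinol may oligomerise before or during the reduction of step 4.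

- The fallback replaces addition plus acidic reduction by an anionic ortho-quinone methide cascade. It sets out from 3.
- Boc2O, i-Pr2NEt and catalytic DMAP give the aryl tert-butyl carbonate F6, to which one equivalent of aryllithium 6 is added at −78 °C.
- MgBr2·OEt2 and warming trigger transfer of the Boc group to the new alkoxide and loss of tert-butyl carbonate, which gives the ortho-quinone methide F7.
- LiBH4 present in the flask reduces F7 at the benzylic carbon. This comes back to the route at 9 and bypasses 7 and 8.

**Further compounds**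
F1 | step 9 | benzyl 3,5-bis(benzyloxy)-2-[2,3-bis(benzyloxy)benzyl]-6-[(2E)-3-ethoxyprop-2-enoyl]phenyl carbonate | CCO/C=C/C(=O)c1c(OC(=O)OCc2ccccc2)c(Cc3cccc(OCc4ccccc4)c3OCc5ccccc5)c(OCc6ccccc6)cc1OCc7ccccc7
F2 | step 9 | benzyl 3-(benzyloxy)-2-[2,3-bis(benzyloxy)benzyl]-6-[(2E)-3-ethoxyprop-2-enoyl]-5-hydroxyphenyl carbonate | CCO/C=C/C(=O)c1c(OC(=O)OCc2ccccc2)c(Cc3cccc(OCc4ccccc4)c3OCc5ccccc5)c(OCc6ccccc6)cc1O
F3 | step 9 | benzyl 7-(benzyloxy)-6-[2,3-bis(benzyloxy)benzyl]-4-oxo-4H-chromen-5-yl carbonate | O=c1ccoc2cc(OCc3ccccc3)c(Cc4cccc(OCc5ccccc5)c4OCc6ccccc6)c(OC(=O)OCc7ccccc7)c12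
F4 | step 8 | dimethylsulfoxonium 2-{4,6-bis(benzyloxy)-3-[2,3-bis(benzyloxy)benzyl]-2-[(benzyloxycarbonyl)oxy]phenyl}-2-oxoethylide | CS(C)(=O)=CC(=O)c1c(OC(=O)OCc2ccccc2)c(Cc3cccc(OCc4ccccc4)c3OCc5ccccc5)c(OCc6ccccc6)cc1OCc7ccccc7
F5 | step 8 | benzyl 3,5-bis(benzyloxy)-2-[2,3-bis(benzyloxy)benzyl]-6-(bromoacetyl)phenyl carbonate | BrCC(=O)c1c(OC(=O)OCc2ccccc2)c(Cc3cccc(OCc4ccccc4)c3OCc5ccccc5)c(OCc6ccccc6)cc1OCc7ccccc7
F6 | step 3 | 3,5-bis(benzyloxy)-2-formylphenyl tert-butyl carbonate | O=Cc1c(OC(=O)OC(C)(C)C)cc(OCc2ccccc2)cc1OCc3ccccc3
F7 | step 3 | 3,5-bis(benzyloxy)-6-[2,3-bis(benzyloxy)benzylidene]cyclohexa-2,4-dien-1-one | O=C1C=C(OCc2ccccc2)C=C(OCc3ccccc3)C1=Cc4cccc(OCc5ccccc5)c4OCc6ccccc6
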